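The carbocycle of the epoxide end group (C1–C6, carotenoid numbering; C1 gem-dimethyl, C3 oxygenated, C5 methyl-bearing) is built by one-carbon enlargement of a cyclopentanone. Diazoethane inserts a CH(CH3) unit, the future C5, between the carbonyl carbon (future C6) and the unsubstituted α-methylene of (S)-4-silyloxy-2,2-dimethylcyclopentanone. One operation delivers the full trimethylcyclohexanone pattern with C3 already set; the uncontrolled C5 methyl centre is erased on enol triflate formation. Because the acetylenic end ring has the same pattern, the one ring-expanded ketone supplies both termini. The polyene–butenolide core then follows from Sonogashira/lactonisation, Suzuki and Stille couplings.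

Key step: step 4

Assumption: the CuCl/(R,S)-Josiphos catalyst of step 2 is taken to deliver boron to the enone face that leads to (S)-4; should the sense be opposite, the mirror-image ligand is used and nothing else changes.

Step 1
Reactants: 1 2,2-dimethylcyclopentan-1-one
Product: 2 5,5-dimethylcyclopent-2-en-1-one
Conditions: IBX, DMSO, 75 °C
Reagents that add atoms: none
Why: IBX α,β-dehydrogenation of the ketone can only proceed towards the methylene side because the other α-carbon is quaternary, so a single enone should form.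

Step 2
Reactants: 2 5,5-dimethylcyclopent-2-en-1-one
Product: 4 (4S)-4-hydroxy-2,2-dimethylcyclopentan-1-one, via β-boryl ketone 3 (not isolated)
Conditions: B2pin2, CuCl (3 mol%), NaOtBu (6 mol%), (R,S)-Josiphos (4 mol%), MeOH, THF, rt; then NaBO3·4H2O, THF/H2O, rt
Reagents that add atoms: sodium perborate [Na+].[O-]OB=O (hydroxyl oxygen of 4); bis(pinacolato)diboron CC1(C)OB(OC1(C)C)B1OC(C)(C)C(C)(C)O1 (boron of 3)
Why: Copper-catalysed asymmetric conjugate borylation places boron on one face of the enone β-carbon under control of the chiral bisphosphine, and perborate oxidation replaces C–B by C–O with retention, which sets the S carbinol centre.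

Step 3
Reactants: 4 (4S)-4-hydroxy-2,2-dimethylcyclopentan-1-one
Product: 5 (4S)-4-[(tert-butyldimethylsilyl)oxy]-2,2-dimethylcyclopentan-1-one
Conditions: TBSCl, imidazole, DMF, rt
Reagents that add atoms: tert-butyldimethylsilyl chloride CC(C)(C)[Si](C)(C)Cl
Why: Standard silylation of a secondary alcohol under conditions mild enough not to trigger β-elimination of the β-oxygenated ketone.

Step 4
Reactants: 5 (4S)-4-[(tert-butyldimethylsilyl)oxy]-2,2-dimethylcyclopentan-1-one
Product: 6 (4R)-4-[(tert-butyldimethylsilyl)oxy]-2,2,6-trimethylcyclohexan-1-one (both C6 epimers)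
Conditions: CH3CHN2 (pre-formed ethereal solution), Sc(OTf)3 (10 mol%), CH2Cl2/toluene, −78 → −40 °C
Reagents that add atoms: diazoethane CC=[N+]=[N-]
Why: The Sc(OTf)3-activated carbonyl of 5 is attacked by the nucleophilic carbon of diazoethane to give a β-diazonium alkoxide, and a 1,2-shift of a ring α-carbon anti to the departing N2 gives the six-membered ketone (Lewis-acid-catalysed diazoalkane homologation of the Tiffeneau–Demjanov type). No ring is closed; the cyclopentanone is enlarged by one carbon through the 1,2-alkyl shift, which also turns the base-labile β-silyloxy ketone into a γ-silyloxy ketone. The selectivity needed is migration of the C5 methylene rather than the quaternary C2: diazoalkane homologations favour shift of the less substituted α-carbon, and the gem-dimethyl group disfavours the conformer that places C2 anti to N2. The existing oxygenated stereocentre is remote from the reacting atoms and is carried over unchanged (its descriptor becomes R only through a change of priorities). The one new stereocentre, the methyl-bearing C6, is not controlled and need not be, since both epimers give the same enolate in step 5. A second insertion should be slow because the product carbonyl is flanked by a quaternary and a tertiary carbon.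

Step 5
Reactants: 6 (4R)-4-[(tert-butyldimethylsilyl)oxy]-2,2,6-trimethylcyclohexan-1-one
Product: 7 (4R)-4-[(tert-butyldimethylsilyl)oxy]-2,6,6-trimethylcyclohex-1-en-1-yl trifluoromethanesulfonate
Conditions: LDA, THF, −78 → 0 °C; PhNTf2, −78 °C → rt
Reagents that add atoms: N-phenylbis(trifluoromethanesulfonimide) O=S(=O)(N(c1ccccc1)S(=O)(=O)C(F)(F)F)C(F)(F)F
Why: Deprotonation is only possible at the methyl-bearing α-carbon, and O-triflation of the enolate funnels both epimers of 6 into one tetrasubstituted enol triflate.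

Step 6
Reactants: 7 (4R)-4-[(tert-butyldimethylsilyl)oxy]-2,6,6-trimethylcyclohex-1-en-1-yl trifluoromethanesulfonate
Product: 8 methyl (4R)-4-[(tert-butyldimethylsilyl)oxy]-2,6,6-trimethylcyclohex-1-ene-1-carboxylate
Conditions: CO (1 atm), Pd(OAc)2 (5 mol%), PPh3 (10 mol%), Et3N, MeOH/DMF, 70 °C
Reagents that add atoms: carbon monoxide [C-]#[O+]; methanol CO
Why: Palladium-catalysed alkoxycarbonylation of the enol triflate (oxidative addition, CO insertion, methanolysis) installs C7 at the ester level.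

Step 7
Reactants: 8 methyl (4R)-4-[(tert-butyldimethylsilyl)oxy]-2,6,6-trimethylcyclohex-1-ene-1-carboxylate
Product: 9 [(4R)-4-[(tert-butyldimethylsilyl)oxy]-2,6,6-trimethylcyclohex-1-en-1-yl]methanol
Conditions: DIBAL-H, CH2Cl2, −78 → 0 °C
Reagents that add atoms: none
Why: DIBAL-H 1,2-reduction of the conjugated ester gives the allylic alcohol and leaves the silyl ether untouched.

Step 8
Reactants: 9 [(4R)-4-[(tert-butyldimethylsilyl)oxy]-2,6,6-trimethylcyclohex-1-en-1-yl]methanol
Product: 10 [(1R,4S,6R)-4-[(tert-butyldimethylsilyl)oxy]-2,2,6-trimethyl-7-oxabicyclo[4.1.0]heptan-1-yl]methanol (epoxide trans to the silyloxy group)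
Conditions: Ti(OiPr)4 (1.0 equiv), D-(−)-DET (1.2 equiv), tBuOOH, 4 Å MS, CH2Cl2, −20 °C
Reagents that add atoms: tert-butyl hydroperoxide CC(C)(C)OO
Why: Sharpless asymmetric epoxidation of the allylic alcohol, in which D-(−)-tartrate should deliver oxygen to the ring face anti to the silyloxy group (also the less hindered face), sets both epoxide centres at once.

Step 9
Reactants: 10 the epoxy alcohol
Product: 11 (1S,4S,6R)-4-[(tert-butyldimethylsilyl)oxy]-2,2,6-trimethyl-7-oxabicyclo[4.1.0]heptane-1-carbaldehyde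
Conditions: nPr4N[RuO4] (5 mol%), NMO, 4 Å MS, CH2Cl2, rt
Reagents that add atoms: none
Why: Ley–Griffith oxidation is neutral, so the acid-sensitive epoxide survives, and the aldehyde formed is not enolisable.

Step 10
Reactants: 11 the epoxy aldehyde
Product: 12 (1S,4S,6R)-4-[(tert-butyldimethylsilyl)oxy]-1-[(E)-2-iodoethenyl]-2,2,6-trimethyl-7-oxabicyclo[4.1.0]heptane
Conditions: CrCl2, CHI3, THF, 0 °C → rt
Reagents that add atoms: iodoform IC(I)I
Why: Takai olefination, in which the gem-dichromium reagent adds to the aldehyde and eliminates to the E-vinyl iodide; the fully substituted epoxide should be left alone.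

Step 11
Reactants: 12 the E-vinyl iodide
Product: 14 tributyl{(E)-2-[(1S,4S,6R)-4-[(tert-butyldimethylsilyl)oxy]-2,2,6-trimethyl-7-oxabicyclo[4.1.0]heptan-1-yl]ethenyl}stannane, via vinyllithium 13 (not isolated)
Conditions: t-BuLi (2.1 equiv), Et2O, −78 °C; then Bu3SnCl, −78 °C → rt
Reagents that add atoms: tributyltin chloride CCCC[Sn](Cl)(CCCC)CCCC
Why: Iodine–lithium exchange and stannylation both proceed with retention of alkene geometry, and the in-plane vinyl carbanion cannot open the neighbouring hindered epoxide at −78 °C.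

Step 12
Reactants: 14 the silyl-protected vinylstannane
Product: 15 (1R,3S,6S)-1,5,5-trimethyl-6-[(E)-2-(tributylstannyl)ethenyl]-7-oxabicyclo[4.1.0]heptan-3-ol
Conditions: TBAF, THF, rt
Reagents that add atoms: none
Why: Fluoride-induced desilylation, to which the vinylstannane and the epoxide are inert.

Step 13
Reactants: 7 the enol triflate; 16 (2E)-3-methylpent-2-en-4-yn-1-ol
Product: 17 (2E)-5-[(4R)-4-[(tert-butyldimethylsilyl)oxy]-2,6,6-trimethylcyclohex-1-en-1-yl]-3-methylpent-2-en-4-yn-1-ol
Conditions: Pd(PPh3)4 (5 mol%), CuI (10 mol%), iPr2NH, DMF, rt → 40 °C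
Reagents that add atoms: none
Why: Sonogashira coupling of the enol triflate with the terminal alkyne joins ring A to the first chain unit and leaves the E alkene of the enynol untouched.

Step 14
Reactants: 17 the silyl-protected enynol
Product: 18 (1R)-4-[(3E)-5-hydroxy-3-methylpent-3-en-1-yn-1-yl]-3,5,5-trimethylcyclohex-3-en-1-ol
Conditions: TBAF, THF, rt
Reagents that add atoms: none
Why: Fluoride-induced desilylation frees the ring hydroxyl before the chain is extended.

Step 15
Reactants: 18 the diol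
Product: 19 (2E)-5-[(4R)-4-hydroxy-2,6,6-trimethylcyclohex-1-en-1-yl]-3-methylpent-2-en-4-ynal
Conditions: MnO2, CH2Cl2, rt
Reagents that add atoms: none
Why: MnO2 oxidises only the allylic primary alcohol and leaves the saturated secondary alcohol.

Step 16
Reactants: 19 the hydroxy enal
Product: 20 (1R)-3,5,5-trimethyl-4-[(3E,5E)-3-methyl-6-(4,4,5,5-tetramethyl-1,3,2-dioxaborolan-2-yl)hexa-3,5-dien-1-yn-1-yl]cyclohex-3-en-1-ol
Conditions: CrCl2, Cl2CHBpin, LiI, THF, rt
Reagents that add atoms: 2-(dichloromethyl)-4,4,5,5-tetramethyl-1,3,2-dioxaborolane ClC(Cl)B1OC(C)(C)C(C)(C)O1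
Why: Takai–Utimoto boryl-olefination, in which the gem-dichromium boronate adds to the enal and eliminates to the E-alkenylboronate; the free hydroxyl is tolerated.

Step 17
Reactants: 21 propiolic acid
Product: 22 (2E)-2,3-dibromoprop-2-enoic acid
Conditions: Br2, CHCl3, rt, dark
Reagents that add atoms: bromine BrBr
Why: Anti addition of bromine across the alkyne gives the E dibromide, in which the C3 bromide is cis to the carboxyl group as lactonisation requires.

Step 18
Reactants: 22 (2E)-2,3-dibromoprop-2-enoic acid; 16 (2E)-3-methylpent-2-en-4-yn-1-ol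
Product: 24 (5Z)-3-bromo-5-[(2E)-4-hydroxy-2-methylbut-2-en-1-ylidene]furan-2(5H)-one, via enynoic acid 23 (not isolated)
Conditions: PdCl2(PPh3)2 (5 mol%), CuI (10 mol%), Et3N, MeCN, rt
Reagents that add atoms: none
Why: Tandem Sonogashira coupling and 5-exo-dig lactonisation, in which the more electrophilic C3–Br couples with retention and anti addition of the carboxylate across the metal-activated alkyne gives the Z-ylidene butenolide while the C2–Br stays as a handle.

Step 19
Reactants: 24 the bromobutenolide alcohol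
Product: 25 (2E,4Z)-4-(4-bromo-5-oxofuran-2(5H)-ylidene)-3-methylbut-2-enal
Conditions: MnO2, CH2Cl2, rt
Reagents that add atoms: none
Why: Mild heterogeneous oxidation of the allylic alcohol under neutral conditions that the ylidene butenolide should tolerate.

Step 20
Reactants: 25 the bromobutenolide enal
Product: 26 (5Z)-3-bromo-5-[(2E,4E)-5-iodo-2-methylpenta-2,4-dien-1-ylidene]furan-2(5H)-one
Conditions: CrCl2, CHI3, THF/dioxane, 0 °C
Reagents that add atoms: iodoform IC(I)I
Why: Takai olefination converts the enal into the E-dienyl iodide, and the vinylic C–Br bond is not touched by CrCl2 in the absence of a nickel co-catalyst.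

Step 21
Reactants: 20 the dienylboronate; 26 the dienyl iodide
Product: 27 (5Z)-3-bromo-5-[(2E,4E,6E,8E)-11-[(4R)-4-hydroxy-2,6,6-trimethylcyclohex-1-en-1-yl]-2,9-dimethylundeca-2,4,6,8-tetraen-10-yn-1-ylidene]furan-2(5H)-one
Conditions: Pd(PPh3)4 (10 mol%), TlOEt, THF/H2O (3:1), rt, dark
Reagents that add atoms: none
Why: Suzuki–Miyaura coupling with retention at both alkenes, in which oxidative addition to the dienyl C–I bond should be much faster at room temperature than to the butenolide C–Br bond and TlOEt makes transmetalation fast enough to keep the exposure to base short.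

Step 22
Reactants: 27 the bromo polyene; 15 the hydroxy vinylstannane
Product: 28 pyrrhoxanthinol (CNP0180336.1), (5Z)-5-[(2E,4E,6E,8E)-11-[(4R)-4-hydroxy-2,6,6-trimethylcyclohex-1-en-1-yl]-2,9-dimethylundeca-2,4,6,8-tetraen-10-yn-1-ylidene]-3-{(E)-2-[(1S,4S,6R)-4-hydroxy-2,2,6-trimethyl-7-oxabicyclo[4.1.0]heptan-1-yl]ethenyl}furan-2(5H)-one
Conditions: Pd2(dba)3 (5 mol%), AsPh3 (40 mol%), NMP, 45 °C, dark
Reagents that add atoms: none
Why: Stille coupling at the butenolide C3–Br bond with retention of the E-vinylstannane geometry, under neutral conditions that should spare the epoxide, the ylidene butenolide and both free hydroxyl groups.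

Compound list
1 | 2,2-dimethylcyclopentan-1-one | CC1(C)CCCC1=O | starting material
2 | 5,5-dimethylcyclopent-2-en-1-one | CC1(C)CC=CC1=O | intermediate
3 | (4S)-2,2-dimethyl-4-(4,4,5,5-tetramethyl-1,3,2-dioxaborolan-2-yl)cyclopentan-1-one | CC1(C)C[C@H](B2OC(C)(C)C(C)(C)O2)CC1=O | intermediate
4 | (4S)-4-hydroxy-2,2-dimethylcyclopentan-1-one | CC1(C)C[C@H](O)CC1=O | intermediate
5 | (4S)-4-[(tert-butyldimethylsilyl)oxy]-2,2-dimethylcyclopentan-1-one | CC1(C)C[C@H](O[Si](C)(C)C(C)(C)C)CC1=O | intermediate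
6 | (4R)-4-[(tert-butyldimethylsilyl)oxy]-2,2,6-trimethylcyclohexan-1-one, both C6 epimers | CC1C[C@@H](O[Si](C)(C)C(C)(C)C)CC(C)(C)C1=O | intermediate
7 | (4R)-4-[(tert-butyldimethylsilyl)oxy]-2,6,6-trimethylcyclohex-1-en-1-yl trifluoromethanesulfonate | CC1=C(OS(=O)(=O)C(F)(F)F)C(C)(C)C[C@H](O[Si](C)(C)C(C)(C)C)C1 | intermediate
8 | methyl (4R)-4-[(tert-butyldimethylsilyl)oxy]-2,6,6-trimethylcyclohex-1-ene-1-carboxylate | COC(=O)C1=C(C)C[C@@H](O[Si](C)(C)C(C)(C)C)CC1(C)C | intermediate
9 | [(4R)-4-[(tert-butyldimethylsilyl)oxy]-2,6,6-trimethylcyclohex-1-en-1-yl]methanol | OCC1=C(C)C[C@@H](O[Si](C)(C)C(C)(C)C)CC1(C)C | intermediate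
10 | [(1R,4S,6R)-4-[(tert-butyldimethylsilyl)oxy]-2,2,6-trimethyl-7-oxabicyclo[4.1.0]heptan-1-yl]methanol, epoxide trans to OTBS | OC[C@@]12O[C@]1(C)C[C@@H](O[Si](C)(C)C(C)(C)C)CC2(C)C | intermediate
11 | (1S,4S,6R)-4-[(tert-butyldimethylsilyl)oxy]-2,2,6-trimethyl-7-oxabicyclo[4.1.0]heptane-1-carbaldehyde | O=C[C@@]12O[C@]1(C)C[C@@H](O[Si](C)(C)C(C)(C)C)CC2(C)C | intermediate
12 | (1S,4S,6R)-4-[(tert-butyldimethylsilyl)oxy]-1-[(E)-2-iodoethenyl]-2,2,6-trimethyl-7-oxabicyclo[4.1.0]heptane | I/C=C/[C@@]12O[C@]1(C)C[C@@H](O[Si](C)(C)C(C)(C)C)CC2(C)C | intermediate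
13 | (E)-vinyllithium derived from 12 | [Li]/C=C/[C@@]12O[C@]1(C)C[C@@H](O[Si](C)(C)C(C)(C)C)CC2(C)C | intermediate
14 | tributyl{(E)-2-[(1S,4S,6R)-4-[(tert-butyldimethylsilyl)oxy]-2,2,6-trimethyl-7-oxabicyclo[4.1.0]heptan-1-yl]ethenyl}stannane | CCCC[Sn](CCCC)(CCCC)/C=C/[C@@]12O[C@]1(C)C[C@@H](O[Si](C)(C)C(C)(C)C)CC2(C)C | intermediate
15 | (1R,3S,6S)-1,5,5-trimethyl-6-[(E)-2-(tributylstannyl)ethenyl]-7-oxabicyclo[4.1.0]heptan-3-ol | CCCC[Sn](CCCC)(CCCC)/C=C/[C@@]12O[C@]1(C)C[C@@H](O)CC2(C)C | intermediate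
16 | (2E)-3-methylpent-2-en-4-yn-1-ol | C#C/C(C)=C/CO | starting material
17 | (2E)-5-[(4R)-4-[(tert-butyldimethylsilyl)oxy]-2,6,6-trimethylcyclohex-1-en-1-yl]-3-methylpent-2-en-4-yn-1-ol | CC1=C(C#C/C(C)=C/CO)C(C)(C)C[C@H](O[Si](C)(C)C(C)(C)C)C1 | intermediate
18 | (1R)-4-[(3E)-5-hydroxy-3-methylpent-3-en-1-yn-1-yl]-3,5,5-trimethylcyclohex-3-en-1-ol | CC1=C(C#C/C(C)=C/CO)C(C)(C)C[C@H](O)C1 | intermediate
19 | (2E)-5-[(4R)-4-hydroxy-2,6,6-trimethylcyclohex-1-en-1-yl]-3-methylpent-2-en-4-ynal | CC1=C(C#C/C(C)=C/C=O)C(C)(C)C[C@H](O)C1 | intermediate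
20 | (1R)-3,5,5-trimethyl-4-[(3E,5E)-3-methyl-6-(4,4,5,5-tetramethyl-1,3,2-dioxaborolan-2-yl)hexa-3,5-dien-1-yn-1-yl]cyclohex-3-en-1-ol | CC1=C(C#C/C(C)=C/C=C/B2OC(C)(C)C(C)(C)O2)C(C)(C)C[C@H](O)C1 | intermediate
21 | propiolic acid | C#CC(=O)O | starting material
22 | (2E)-2,3-dibromoprop-2-enoic acid | OC(=O)/C(Br)=C\Br | intermediate
23 | (2E,6E)-2-bromo-8-hydroxy-6-methylocta-2,6-dien-4-ynoic acid | OC(=O)/C(Br)=C\C#C/C(C)=C/CO | intermediate
24 | (5Z)-3-bromo-5-[(2E)-4-hydroxy-2-methylbut-2-en-1-ylidene]furan-2(5H)-one | OC/C=C(C)/C=C1C=C(Br)C(=O)O/1 | intermediate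
25 | (2E,4Z)-4-(4-bromo-5-oxofuran-2(5H)-ylidene)-3-methylbut-2-enal | O=C/C=C(C)/C=C1C=C(Br)C(=O)O/1 | intermediate
26 | (5Z)-3-bromo-5-[(2E,4E)-5-iodo-2-methylpenta-2,4-dien-1-ylidene]furan-2(5H)-one | I/C=C/C=C(C)/C=C1C=C(Br)C(=O)O/1 | intermediate
27 | (5Z)-3-bromo-5-[(2E,4E,6E,8E)-11-[(4R)-4-hydroxy-2,6,6-trimethylcyclohex-1-en-1-yl]-2,9-dimethylundeca-2,4,6,8-tetraen-10-yn-1-ylidene]furan-2(5H)-one | CC1=C(C#C/C(C)=C/C=C/C=C/C=C(C)/C=C2C=C(Br)C(=O)O/2)C(C)(C)C[C@H](O)C1 | intermediate
28 | pyrrhoxanthinol (CNP0180336.1) | CC1=C(C#C/C(C)=C/C=C/C=C/C=C(C)/C=C2C=C(/C=C/[C@@]34O[C@]3(C)C[C@@H](O)CC4(C)C)C(=O)O/2)C(C)(C)C[C@H](O)C1 | target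

Total step count: 22. Longest linear sequence: 13 steps (steps 1–12, then step 22).

Steps most likely to fail

Step 4. The 1,2-shift may take the wrong course: migration of the quaternary α-carbon, collapse of the betaine to an epoxide, or Lewis-acid-induced loss of the β-silyloxy group before insertion. The fallback sets out from 5 and comes back at 6, and fixes the position of the inserted carbon by an enol ether instead of by migratory aptitude. Soft enolisation of 5 (TMSOTf, Et3N, CH2Cl2, 0 °C) can only give the trimethylsilyl enol ether F1, because the other α-carbon is quaternary. Ethylidene transfer (CH3CHI2, Et2Zn, Furukawa-type Simmons–Smith) gives the siloxycyclopropane F2. FeCl3 in DMF (Ito–Saegusa ring enlargement) cleaves the internal cyclopropane bond to the ring-expanded β-chloro ketone F3, NaOAc in MeOH eliminates HCl to the enone F4, and H2 over Pd/C returns 6.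

Step 21. Oxidative addition may not discriminate cleanly between the dienyl iodide and the butenolide bromide, and the aqueous base needed for transmetalation may open the butenolide. The fallback sets out from 19 and 25 and comes back at 27, joining the same carbons by olefination without palladium. Vinylmagnesium bromide (excess, THF, −78 °C) adds to 19 to give the bis-allylic carbinol F5. HBr·PPh3 in MeOH converts it with allylic transposition into the E-dienyl phosphonium bromide F6. Wittig olefination of 25 with the ylide of F6 (NaHMDS, THF, −78 °C), followed by iodine-catalysed equilibration of the new double bond to E, gives 27.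

Step 22. Transmetalation of the vinylstannane next to the quaternary epoxide carbon may be slow, so that protodestannylation, E/Z isomerisation or decomposition of the long polyene competes on prolonged warming. The fallback sets out from 24 and 15 and comes back at 28, moving the Stille coupling to a small, robust substrate that can be forced. Coupling of 24 with 15 (Pd2(dba)3, AsPh3, NMP, 60 °C) gives the epoxy dienyl butenolide alcohol F7. MnO2 gives the aldehyde F8, Takai olefination (CrCl2, CHI3) gives the dienyl iodide F9, and Suzuki coupling of F9 with 20 (Pd(PPh3)4, TlOEt, THF/H2O, rt) gives 28.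

Further compounds
F1 | step 4 | (3S)-3-[(tert-butyldimethylsilyl)oxy]-5,5-dimethyl-1-[(trimethylsilyl)oxy]cyclopent-1-ene | CC1(C)C[C@H](O[Si](C)(C)C(C)(C)C)C=C1O[Si](C)(C)C
F2 | step 4 | 4-[(tert-butyldimethylsilyl)oxy]-2,2,6-trimethyl-1-[(trimethylsilyl)oxy]bicyclo[3.1.0]hexane (configuration at the oxygenated carbon as in 5, cyclopropane isomers) | CC1C2[C@@H](O[Si](C)(C)C(C)(C)C)CC(C)(C)C12O[Si](C)(C)C
F3 | step 4 | (4S)-4-[(tert-butyldimethylsilyl)oxy]-3-chloro-2,6,6-trimethylcyclohexan-1-one (isomers at C2 and C3) | CC1C(Cl)[C@@H](O[Si](C)(C)C(C)(C)C)CC(C)(C)C1=O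
F4 | step 4 | (4S)-4-[(tert-butyldimethylsilyl)oxy]-2,6,6-trimethylcyclohex-2-en-1-one | CC1=C[C@@H](O[Si](C)(C)C(C)(C)C)CC(C)(C)C1=O
F5 | step 21 | (4E)-7-[(4R)-4-hydroxy-2,6,6-trimethylcyclohex-1-en-1-yl]-5-methylhepta-1,4-dien-6-yn-3-ol (both carbinol epimers) | CC1=C(C#C/C(C)=C/C(O)C=C)C(C)(C)C[C@H](O)C1
F6 | step 21 | [(2E,4E)-7-[(4R)-4-hydroxy-2,6,6-trimethylcyclohex-1-en-1-yl]-5-methylhepta-2,4-dien-6-yn-1-yl]triphenylphosphonium bromide | CC1=C(C#C/C(C)=C/C=C/C[P+](c2ccccc2)(c2ccccc2)c2ccccc2)C(C)(C)C[C@H](O)C1.[Br-]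
F7 | step 22 | (5Z)-5-[(2E)-4-hydroxy-2-methylbut-2-en-1-ylidene]-3-{(E)-2-[(1S,4S,6R)-4-hydroxy-2,2,6-trimethyl-7-oxabicyclo[4.1.0]heptan-1-yl]ethenyl}furan-2(5H)-one | OC/C=C(C)/C=C1C=C(/C=C/[C@@]23O[C@]2(C)C[C@@H](O)CC3(C)C)C(=O)O/1
F8 | step 22 | (2E,4Z)-4-[4-{(E)-2-[(1S,4S,6R)-4-hydroxy-2,2,6-trimethyl-7-oxabicyclo[4.1.0]heptan-1-yl]ethenyl}-5-oxofuran-2(5H)-ylidene]-3-methylbut-2-enal | O=C/C=C(C)/C=C1C=C(/C=C/[C@@]23O[C@]2(C)C[C@@H](O)CC3(C)C)C(=O)O/1
F9 | step 22 | (5Z)-3-{(E)-2-[(1S,4S,6R)-4-hydroxy-2,2,6-trimethyl-7-oxabicyclo[4.1.0]heptan-1-yl]ethenyl}-5-[(2E,4E)-5-iodo-2-methylpenta-2,4-dien-1-ylidene]furan-2(5H)-one | I/C=C/C=C(C)/C=C1C=C(/C=C/[C@@]23O[C@]2(C)C[C@@H](O)CC3(C)C)C(=O)O/1
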